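The runs are simulated for substances that don't exist.

The south-east run at 10.0 min and the east run at 25.0 min hold nearly the same target, 11.6% and 11.8%, though the south-east run charges 2.27 times the reagent. So reagent and time seem to trade against each other.

| flask | starting material | reagent in the second phase | protic impurity | remark | time | volume of the second phase over the first |
|---|---|---|---|---|---|---|
| east | 0.11 M | 0.088 M | 0.022 M | run made earlier |  |  |
| south-east | 0.11 M | 0.20 M | 0.022 M | run made earlier |  |  |
| north-east | 0.055 M | 0.132 M | 0.022 M | run made earlier |  |  |
| flask | 0.11 M | 0.132 M | 0.0220 M |  | 1.0 h | 1.0 |

| run | time / min | target / % | starting material / % |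
|---|---|---|---|
| east | 10.0 | 5.3 | 95.4 |
| east | 25.0 | 11.8 | 87.0 |
| east | 50.0 | 21.6 | 79.2 |
| east | 80.0 | 27.8 | 71.8 |
| south-east | 10.0 | 11.6 | 87.2 |
| south-east | 25.0 | 24.2 | 73.0 |
| south-east | 50.0 | 38.5 | 55.8 |
| south-east | 80.0 | 45.4 | 44.8 |
| north-east | 10.0 | 7.9 | 91.3 |
| north-east | 25.0 | 18.4 | 81.6 |
| north-east | 50.0 | 30.2 | 65.7 |
| north-east | 80.0 | 39.0 | 54.7 |

(each reading ± 1 percentage point)

- in the second phase: reagent in the second phase; everything else is in the first
- charges count per volume of the first phase; a concentration in a rate is the amount of a species over the volume of its own phase; every rate counts per litre of the first phase
- the earlier runs hold the two phases in the same ratio of volumes as the flask asked about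

- ash: doubling the amount of reagent in the second phase, all else as stated
- cedar: doubling the transfer coefficient of the reagent in the second phase, all else as stated

- target at 1.0 h, in percent of the starting material charged
- the change that raises the amount of target at 1.0 h, in percent of the starting material charged most ("none" if none brings more than 2 percentage points) (ash / cedar / none)
- amount of target at 1.0 h, in percent of the starting material charged, after ash

I freeze the reagent at its charge, a pseudo-first-order treatment. The last readings of the east and south-east runs then give a mean constant of 0.0486 /M/min. The flask's exposure θ is 0.385, that constant times reagent charged times time; it counts the e-fold falls of starting material paid for.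

The east run at 80.0 min stands at 0.342 and the south-east run at 50.0 min at 0.486, with the flask's charge of starting material. Between their targets I read 31.0% for the flask.

Is one number enough? Not for these runs: the north-east run, with half the starting material, has 65.7% of it left at an exposure of 0.321, less than the east run's 71.8% at 0.342.

Ash takes θ to 0.770, beside the south-east run's last 0.778, so I expect about 45.4%. For cedar, a fixed supply across the phases should give twice the percent from that halved charge, yet the first readings per reagent charged stand at a ratio of 1.03. I choose ash.

The forecast says 31.5% (29% to 34%), ash, and 45% (41% to 49%) after it, holding that “transfer is not limiting and cedar should do almost nothing”.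

    reagent in the reaction phase + target → over-reacted product (k = 0.0690 /M/min)
    reagent in the reaction phase ⇌ reagent in the second phase, rate k2*([reagent in the reaction phase] - [reagent in the second phase]/K2) per volume of the first phase (partition coefficient = 1.30, kL = 1.10 /min)
    reagent in the reaction phase + protic impurity → quenched reagent (k = 0.180 /M/min)
    starting material + reagent in the reaction phase → target (k = 0.160 /M/min)

The flask gives 31.5%; ash wins with 16 percentage points against 0.12 points for cedar, and reaches 47.2%. At 1.00 h the flask still makes target 4.80 times faster than it uses it up. Put to use again, θ gives 68.0% of the starting material left, and the flask holds 65.2%.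

A neighbour charged with 0.28 M of starting material has the same θ, so the reckoning again leaves 68.0%. Computed, it holds 73% starting material and 25.5% target.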